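**Plan**
1. Retrosynthesis: the last cut is the CH2–CH2 bond C8–C9 of ring A together with the O–C7 bond of ring B (one cascade). Earlier cuts are C1–C2 (bromomethyl ketone, then reduction), C3=C4 (Z-olefination), C6–C7 (conjugate addition) and C10–C11 (reverse prenylation).
2. Forward: a temporary dihydropyranone ring (O, C10, C11, C6, C5, C4) is made first, used to set C6 and opened. The chain is then extended to the acyclic bromohydrin 15, and the last step closes ring A and then ring B.
3. Stereochemistry: C10 comes from a Brown prenylboration (as C–O, inverted to C–Br in the cascade). C6 is relayed from C10 by trans-selective cuprate addition to the lactone, C7 is set by the chair transition state of the cascade, and C2 by CBS reduction. The Z-alkene comes from a Still–Gennari olefination.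
4. Enabling feature: in ring A the new bond lies between the CHBr carbon C10 and the quaternary ether carbon C7. The array Br–C10H–C9H2–C8H2–C7(CH3)–O is what results when a bromonium ion is opened at its CH2 end by the CH2 terminus of an isopropenyl group and the tertiary cation is caught by the oxygen of ring B.
5. Helpers: the δ-lactone ring (opened in step 5), the mesylate on C10 (leaves in step 12) and the silyl ether on C9 (exchanged for Br in step 9).

Key step: step 12

Remark: locants follow a farnesane-type numbering: C1 = CH2Br on ring B, C2 = OCH, C3 = C(CH3)=, C4 = =CH, C5 = CH2, C6 = ring-fusion CH, C7 = ring-fusion C(CH3)O, C8 and C9 = the CH2 groups of ring A (C8 next to C7), C10 = CHBr, C11 = C(CH3)2; ring A is the cyclohexane, ring B the oxepene.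
Assumption: the facial sense of the prenylboration and of the CBS reduction follows the standard models; the antipodal reagent would be used if either proved opposite.

Step 1
Reactants: 1 2-[(tert-butyldimethylsilyl)oxy]acetaldehyde
Product: 3 (S)-1-[(tert-butyldimethylsilyl)oxy]-3,3-dimethylpent-4-en-2-ol, via diisopinocampheylborinate ester 2 (not isolated)
Conditions: (−)-Ipc2BOMe, prenylmagnesium chloride, Et2O/THF, −78 → 0 °C; then 1, −78 °C; then NaOH, H2O2
Reagents that add atoms: prenylmagnesium chloride, CC(C)=CC[Mg]Cl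
Why: Brown asymmetric allylboration in its reverse-prenylation form: the prenylborane adds through its γ-carbon in a closed chair transition state, and the isopinocampheyl groups derived from (+)-α-pinene should direct attack to the Si face of the aldehyde, setting the (S)-carbinol (future C10) next to the new quaternary C11.

Step 2
Reactants: 3 (S)-1-[(tert-butyldimethylsilyl)oxy]-3,3-dimethylpent-4-en-2-ol
Product: 4 (S)-1-[(tert-butyldimethylsilyl)oxy]-3,3-dimethylpent-4-en-2-yl acrylate
Conditions: CH2=CHCOCl, Et3N, DMAP (cat.), CH2Cl2, 0 °C → rt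
Reagents that add atoms: acryloyl chloride, C=CC(=O)Cl
Why: O-acylation of a secondary alcohol with an acid chloride under nucleophilic catalysis, which leaves the stereocenter untouched.

Step 3
Reactants: 4 (S)-1-[(tert-butyldimethylsilyl)oxy]-3,3-dimethylpent-4-en-2-yl acrylate
Product: 5 (S)-6-{[(tert-butyldimethylsilyl)oxy]methyl}-5,5-dimethyl-5,6-dihydro-2H-pyran-2-one
Conditions: second-generation Grubbs catalyst RuCl2(=CHPh)(H2IMes)(PCy3) (5 mol%), toluene, 80 °C, 0.005 M
Reagents that add atoms: none
Why: Ring-closing metathesis of an acrylate with a terminal alkene should give the α,β-unsaturated δ-lactone, the gem-dimethyl group favouring closure; this temporary ring will relay the C10 configuration to C6.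

Step 4
Reactants: 5 (S)-6-{[(tert-butyldimethylsilyl)oxy]methyl}-5,5-dimethyl-5,6-dihydro-2H-pyran-2-one
Product: 7 (4R,6S)-6-{[(tert-butyldimethylsilyl)oxy]methyl}-5,5-dimethyl-4-(prop-1-en-2-yl)tetrahydro-2H-pyran-2-one, via silyl ketene acetal 6 (not isolated)
Conditions: CH2=C(CH3)MgBr, CuBr·SMe2 (20 mol%), Me3SiCl, THF, −78 → −40 °C; then aq NH4Cl
Reagents that add atoms: isopropenylmagnesium bromide, CC(=C)[Mg]Br
Why: Copper-catalysed, chlorosilane-accelerated conjugate addition of a Grignard reagent, in which axial attack on the half-chair anti to the C6 substituent of the dihydropyranone should give the trans-4,6 lactone and so set C6 (target numbering) from C10.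

Step 5
Reactants: 7 (4R,6S)-6-{[(tert-butyldimethylsilyl)oxy]methyl}-5,5-dimethyl-4-(prop-1-en-2-yl)tetrahydro-2H-pyran-2-one
Product: 8 (3R,5S)-6-[(tert-butyldimethylsilyl)oxy]-5-hydroxy-N-methoxy-N,4,4-trimethyl-3-(prop-1-en-2-yl)hexanamide
Conditions: MeNH(OMe)·HCl, AlMe3, CH2Cl2, 0 °C → rt; aq potassium sodium tartrate; crude used at once
Reagents that add atoms: N,O-dimethylhydroxylamine hydrochloride, CNOC.Cl
Why: Weinreb aminolysis of a lactone with the aluminium amide should open the temporary ring and free the C10 hydroxyl, and the hindered hydroxy amide is carried on crude to avoid relactonisation.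

Step 6
Reactants: 8 (3R,5S)-6-[(tert-butyldimethylsilyl)oxy]-5-hydroxy-N-methoxy-N,4,4-trimethyl-3-(prop-1-en-2-yl)hexanamide
Product: 9 (2S,4R)-1-[(tert-butyldimethylsilyl)oxy]-6-[methoxy(methyl)amino]-3,3-dimethyl-6-oxo-4-(prop-1-en-2-yl)hexan-2-yl methanesulfonate
Conditions: MsCl, Et3N, CH2Cl2, −10 → 0 °C
Reagents that add atoms: methanesulfonyl chloride, CS(=O)(=O)Cl
Why: Mesylation through the sulfene tolerates the hindered neopentylic alcohol, and the resulting secondary mesylate is inert to SN2 attack, so it can be carried as the latent leaving group of the key step.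

Step 7
Reactants: 9 (2S,4R)-1-[(tert-butyldimethylsilyl)oxy]-6-[methoxy(methyl)amino]-3,3-dimethyl-6-oxo-4-(prop-1-en-2-yl)hexan-2-yl methanesulfonate
Product: 10 (2S,4R)-1-[(tert-butyldimethylsilyl)oxy]-3,3-dimethyl-6-oxo-4-(prop-1-en-2-yl)hexan-2-yl methanesulfonate
Conditions: i-Bu2AlH, THF, −78 °C
Reagents that add atoms: none
Why: Weinreb amide reduction should stop at the aldehyde through the chelated tetrahedral intermediate, and the mesylate and silyl ether are inert at −78 °C.

Step 8
Reactants: 10 (2S,4R)-1-[(tert-butyldimethylsilyl)oxy]-3,3-dimethyl-6-oxo-4-(prop-1-en-2-yl)hexan-2-yl methanesulfonate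
Product: 11 ethyl (2Z,5R,7S)-8-[(tert-butyldimethylsilyl)oxy]-2,6,6-trimethyl-7-[(methylsulfonyl)oxy]-5-(prop-1-en-2-yl)oct-2-enoate
Conditions: (CF3CH2O)2P(O)CH(CH3)CO2Et, KN(SiMe3)2, 18-crown-6, THF, −78 °C
Reagents that add atoms: ethyl 2-[bis(2,2,2-trifluoroethoxy)phosphoryl]propanoate, CCOC(=O)C(C)P(=O)(OCC(F)(F)F)OCC(F)(F)F
Why: Still–Gennari olefination should give the Z-trisubstituted enoate, which places C2 and C5 cis on the C3=C4 bond as ring B requires.

Step 9
Reactants: 11 ethyl (2Z,5R,7S)-8-[(tert-butyldimethylsilyl)oxy]-2,6,6-trimethyl-7-[(methylsulfonyl)oxy]-5-(prop-1-en-2-yl)oct-2-enoate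
Product: 12 ethyl (2Z,5R,7S)-8-bromo-2,6,6-trimethyl-7-[(methylsulfonyl)oxy]-5-(prop-1-en-2-yl)oct-2-enoate
Conditions: Ph3PBr2, CH2Cl2, 0 °C → rt
Reagents that add atoms: triphenylphosphine dibromide, BrP(Br)(c1ccccc1)(c1ccccc1)c1ccccc1
Why: Direct conversion of a primary silyl ether into a bromide with triphenylphosphine dibromide (Appel-type, through the alkoxyphosphonium ion), while the hindered secondary mesylate should not react.

Step 10
Reactants: 12 ethyl (2Z,5R,7S)-8-bromo-2,6,6-trimethyl-7-[(methylsulfonyl)oxy]-5-(prop-1-en-2-yl)oct-2-enoate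
Product: 14 (2S,4R,6Z)-1,9-dibromo-3,3,7-trimethyl-8-oxo-4-(prop-1-en-2-yl)non-6-en-2-yl methanesulfonate, via lithium hemiketal alkoxide 13 (not isolated)
Conditions: CH2Br2, MeLi·LiBr, THF/Et2O, −78 °C; AcOH quench at −78 °C
Reagents that add atoms: dibromomethane, BrCBr
Why: Halomethyllithium carbenoid homologation of an ester: the carbenoid, made in the presence of the ester, should add 1,2 to give a hemiketal alkoxide that persists at −78 °C and collapses to the bromomethyl ketone only on acidic quench.

Step 11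
Reactants: 14 (2S,4R,6Z)-1,9-dibromo-3,3,7-trimethyl-8-oxo-4-(prop-1-en-2-yl)non-6-en-2-yl methanesulfonate
Product: 15 (2S,4R,6Z,8R)-1,9-dibromo-8-hydroxy-3,3,7-trimethyl-4-(prop-1-en-2-yl)non-6-en-2-yl methanesulfonate
Conditions: (R)-Me-CBS oxazaborolidine (20 mol%), catecholborane, toluene, −78 °C
Reagents that add atoms: none
Why: Corey–Bakshi–Shibata reduction, in which the α-branched alkenyl group acts as the large and CH2Br as the small substituent, so the (R)-catalyst should give the (R)-bromohydrin at C2 while alkenes, bromides and the mesylate stay intact.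

Step 12
Reactants: 15 (2S,4R,6Z,8R)-1,9-dibromo-8-hydroxy-3,3,7-trimethyl-4-(prop-1-en-2-yl)non-6-en-2-yl methanesulfonate
Product: 18 Palisadin B, via bromonium ion 16 (not isolated), via cyclohexyl cation 17 (not isolated)
Conditions: (CF3)2CHOH, 2,6-di-tert-butyl-4-methylpyridine, 0.005 M, 25 → 50 °C
Reagents that add atoms: none
Why: Proposed new method: in the ionising but non-nucleophilic solvent the C10 mesylate should leave with backside participation of the bromine on C9, giving bromonium ion 16 with inversion at C10 and without an external bromine electrophile, which would prefer the two more electron-rich alkenes; the CH2 terminus (C8) of the isopropenyl group then opens 16 at its unhindered CH2 end (C9), and the hydroxyl on C2 captures the tertiary C7 cation 17. The closest known reaction types are the bromonium-initiated polyene cyclisation terminated by a hydroxyl group, the solvolytic generation of enantiopure bromonium ions from β-bromo sulfonates, and the PdCl2-catalysed Cope rearrangement of 2-substituted 1,5-dienes, in which the substituted alkene likewise attacks the CH2 end of an electrophile-bound vinyl group to give a cyclohexyl cation. Ring A closes in a 6-endo mode (endo for both the alkene and the bromonium ion) through a chair, and ring B closes in a 7-exo mode by C–O bond formation at the cationic C7. C10 is fixed by the double displacement (oxygen leaves, bromine bridges and stays, equatorial), and C7 by the chair with the C6 side chain equatorial and anti addition across C7=C8, which puts oxygen equatorial and methyl axial (trans fusion). The step needs attack at the CH2 end and not the CH end of 16 (the CH end is neopentylic, next to quaternary C11), ionisation without methyl shift (bromine is the better neighbouring group and is antiperiplanar), and capture over proton loss (the Z-alkene holds the hydroxyl within reach of C7, and the hindered pyridine buffers the acid).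

**Compound list**
1 | 2-[(tert-butyldimethylsilyl)oxy]acetaldehyde | O=CCO[Si](C)(C)C(C)(C)C | starting material
2 | (S)-1-[(tert-butyldimethylsilyl)oxy]-3,3-dimethylpent-4-en-2-yl diisopinocampheylborinate | C=CC(C)(C)[C@@H](CO[Si](C)(C)C(C)(C)C)OB([C@@H]1C[C@@H]2C[C@H]([C@H]1C)C2(C)C)[C@@H]1C[C@@H]2C[C@H]([C@H]1C)C2(C)C | intermediate
3 | (S)-1-[(tert-butyldimethylsilyl)oxy]-3,3-dimethylpent-4-en-2-ol | C=CC(C)(C)[C@H](O)CO[Si](C)(C)C(C)(C)C | intermediate
4 | (S)-1-[(tert-butyldimethylsilyl)oxy]-3,3-dimethylpent-4-en-2-yl acrylate | C=CC(C)(C)[C@@H](CO[Si](C)(C)C(C)(C)C)OC(=O)C=C | intermediate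
5 | (S)-6-{[(tert-butyldimethylsilyl)oxy]methyl}-5,5-dimethyl-5,6-dihydro-2H-pyran-2-one | O=C1C=CC(C)(C)[C@@H](CO[Si](C)(C)C(C)(C)C)O1 | intermediate
6 | (2S,4R)-2-{[(tert-butyldimethylsilyl)oxy]methyl}-3,3-dimethyl-4-(prop-1-en-2-yl)-6-[(trimethylsilyl)oxy]-3,4-dihydro-2H-pyran | C[Si](C)(C)OC1=C[C@H](C(C)=C)C(C)(C)[C@@H](CO[Si](C)(C)C(C)(C)C)O1 | intermediate
7 | (4R,6S)-6-{[(tert-butyldimethylsilyl)oxy]methyl}-5,5-dimethyl-4-(prop-1-en-2-yl)tetrahydro-2H-pyran-2-one | O=C1C[C@H](C(C)=C)C(C)(C)[C@@H](CO[Si](C)(C)C(C)(C)C)O1 | intermediate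
8 | (3R,5S)-6-[(tert-butyldimethylsilyl)oxy]-5-hydroxy-N-methoxy-N,4,4-trimethyl-3-(prop-1-en-2-yl)hexanamide | CON(C)C(=O)C[C@H](C(C)=C)C(C)(C)[C@H](O)CO[Si](C)(C)C(C)(C)C | intermediate
9 | (2S,4R)-1-[(tert-butyldimethylsilyl)oxy]-6-[methoxy(methyl)amino]-3,3-dimethyl-6-oxo-4-(prop-1-en-2-yl)hexan-2-yl methanesulfonate | CON(C)C(=O)C[C@H](C(C)=C)C(C)(C)[C@H](OS(C)(=O)=O)CO[Si](C)(C)C(C)(C)C | intermediate
10 | (2S,4R)-1-[(tert-butyldimethylsilyl)oxy]-3,3-dimethyl-6-oxo-4-(prop-1-en-2-yl)hexan-2-yl methanesulfonate | O=CC[C@H](C(C)=C)C(C)(C)[C@H](OS(C)(=O)=O)CO[Si](C)(C)C(C)(C)C | intermediate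
11 | ethyl (2Z,5R,7S)-8-[(tert-butyldimethylsilyl)oxy]-2,6,6-trimethyl-7-[(methylsulfonyl)oxy]-5-(prop-1-en-2-yl)oct-2-enoate | CCOC(=O)/C(C)=C\C[C@H](C(C)=C)C(C)(C)[C@H](OS(C)(=O)=O)CO[Si](C)(C)C(C)(C)C | intermediate
12 | ethyl (2Z,5R,7S)-8-bromo-2,6,6-trimethyl-7-[(methylsulfonyl)oxy]-5-(prop-1-en-2-yl)oct-2-enoate | CCOC(=O)/C(C)=C\C[C@H](C(C)=C)C(C)(C)[C@H](OS(C)(=O)=O)CBr | intermediate
13 | lithium hemiketal alkoxide from 12 and bromomethyllithium | [Li+].CCOC([O-])(CBr)/C(C)=C\C[C@H](C(C)=C)C(C)(C)[C@H](OS(C)(=O)=O)CBr | intermediate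
14 | (2S,4R,6Z)-1,9-dibromo-3,3,7-trimethyl-8-oxo-4-(prop-1-en-2-yl)non-6-en-2-yl methanesulfonate | BrCC(=O)/C(C)=C\C[C@H](C(C)=C)C(C)(C)[C@H](OS(C)(=O)=O)CBr | intermediate
15 | (2S,4R,6Z,8R)-1,9-dibromo-8-hydroxy-3,3,7-trimethyl-4-(prop-1-en-2-yl)non-6-en-2-yl methanesulfonate | BrC[C@H](O)/C(C)=C\C[C@H](C(C)=C)C(C)(C)[C@H](OS(C)(=O)=O)CBr | intermediate
16 | C9–C10 bromonium ion derived from 15, as its methanesulfonate | BrC[C@H](O)/C(C)=C\C[C@H](C(C)=C)C(C)(C)[C@@H]1C[Br+]1.CS(=O)(=O)[O-] | intermediate
17 | tertiary C7 cyclohexyl cation (ring A closed), as its methanesulfonate | BrC[C@H](O)/C(C)=C\C[C@H]1C(C)(C)[C@@H](Br)CC[C+]1C.CS(=O)(=O)[O-] | intermediate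
18 | Palisadin B | CC1=CC[C@H]2C(C)(C)[C@@H](Br)CC[C@]2(C)O[C@H]1CBr | target

**Step count**
Total steps: 12. Longest linear sequence: 12 steps (from 1).

**Steps most likely to fail**

Step 12 (proposed new method). Three processes could defeat it:
- ionisation of the mesylate with methyl migration from C11 instead of bromine participation;
- opening of the bromonium ion at its CH end, giving a cyclopentane;
- proton loss from the C7 cation, or capture from the wrong face (cis fusion), instead of the intended ether closure.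

Fallback with known chemistry, setting out from 15 and returning at 18:
- Zinc dust in AcOH/EtOH would reductively eliminate the β-bromo mesylate to the terminal alkene (2R,3Z,6R)-1-bromo-3,7,7-trimethyl-6-(prop-1-en-2-yl)nona-3,8-dien-2-ol F1.
- Cope rearrangement of its 1,5-diene (PdCl2(MeCN)2, THF, rt, or thermally near 200 °C in a sealed tube) would make the same CH2–CH2 bond in an open chain and give the farnesane-type alcohol (2R,3Z,6E)-1-bromo-3,7,11-trimethyldodeca-3,6,10-trien-2-ol F2.
- A bromonium-induced polyene cyclisation terminated by the hydroxyl group (2,4,4,6-tetrabromocyclohexa-2,5-dienone, MeNO2, 0 °C, or Et2SBr·SbBrCl5) would then close ring A at C6–C11 and ring B at O–C7 to return to 18.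
- The cost is that C6 and C10 are erased by the Cope step and the face of the bromonium ion is then controlled only by the remote C2 center, so the diastereomeric ring system would have to be separated.

Step 4. The addition may be sluggish at the β-carbon flanked by the quaternary C11, may lose facial selectivity, or may divert to 1,2-addition at the lactone carbonyl.

Fallback setting out from 5 and returning at 7:
- Conjugate addition of the small nitronate of nitroethane (DBU, MeCN), again by axial attack anti to the C6 substituent, would give (4S,6S)-6-{[(tert-butyldimethylsilyl)oxy]methyl}-5,5-dimethyl-4-(1-nitroethyl)tetrahydro-2H-pyran-2-one F3.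
- A reductive Nef reaction (aqueous TiCl3, NH4OAc buffer) would give the methyl ketone (4S,6S)-4-acetyl-6-{[(tert-butyldimethylsilyl)oxy]methyl}-5,5-dimethyltetrahydro-2H-pyran-2-one F4.
- Wittig methylenation (Ph3P=CH2, THF, −78 → 0 °C), which prefers the ketone over the lactone, would return to 7.

Step 10. The hemiketal alkoxide may collapse early and take up a second carbenoid, MeLi may add to the ester or deprotonate the mesylate methyl group, and the Z-enone may isomerise.

Fallback setting out from 12 and returning at 14, by electrophilic bromination instead of nucleophilic halomethylation: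
- Aminolysis (MeNH(OMe)·HCl, i-PrMgCl, THF, −20 °C) would give the Weinreb amide (2S,4R,6Z)-1-bromo-8-[methoxy(methyl)amino]-3,3,7-trimethyl-8-oxo-4-(prop-1-en-2-yl)oct-6-en-2-yl methanesulfonate F5.
- MeMgBr (THF, −20 °C) would give the methyl ketone (2S,4R,6Z)-1-bromo-3,3,7-trimethyl-8-oxo-4-(prop-1-en-2-yl)non-6-en-2-yl methanesulfonate F6.
- Kinetic enolisation and silylation (LiN(SiMe3)2, Me3SiCl, THF, −78 °C) would give the silyl enol ether (2S,4R,6Z)-1-bromo-3,3,7-trimethyl-4-(prop-1-en-2-yl)-8-[(trimethylsilyl)oxy]nona-6,8-dien-2-yl methanesulfonate F7.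
- N-bromosuccinimide (THF, −78 °C) would brominate the enol ether terminus and return to 14.

**Further compounds**
F1 | step 12 | (2R,3Z,6R)-1-bromo-3,7,7-trimethyl-6-(prop-1-en-2-yl)nona-3,8-dien-2-ol | BrC[C@H](O)/C(C)=C\C[C@H](C(C)=C)C(C)(C)C=C
F2 | step 12 | (2R,3Z,6E)-1-bromo-3,7,11-trimethyldodeca-3,6,10-trien-2-ol | BrC[C@H](O)/C(C)=C\C/C=C(\C)CCC=C(C)C
F3 | step 4 | (4S,6S)-6-{[(tert-butyldimethylsilyl)oxy]methyl}-5,5-dimethyl-4-(1-nitroethyl)tetrahydro-2H-pyran-2-one | O=C1C[C@H](C(C)[N+](=O)[O-])C(C)(C)[C@@H](CO[Si](C)(C)C(C)(C)C)O1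
F4 | step 4 | (4S,6S)-4-acetyl-6-{[(tert-butyldimethylsilyl)oxy]methyl}-5,5-dimethyltetrahydro-2H-pyran-2-one | O=C1C[C@H](C(C)=O)C(C)(C)[C@@H](CO[Si](C)(C)C(C)(C)C)O1
F5 | step 10 | (2S,4R,6Z)-1-bromo-8-[methoxy(methyl)amino]-3,3,7-trimethyl-8-oxo-4-(prop-1-en-2-yl)oct-6-en-2-yl methanesulfonate | CON(C)C(=O)/C(C)=C\C[C@H](C(C)=C)C(C)(C)[C@H](OS(C)(=O)=O)CBr
F6 | step 10 | (2S,4R,6Z)-1-bromo-3,3,7-trimethyl-8-oxo-4-(prop-1-en-2-yl)non-6-en-2-yl methanesulfonate | CC(=O)/C(C)=C\C[C@H](C(C)=C)C(C)(C)[C@H](OS(C)(=O)=O)CBr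
F7 | step 10 | (2S,4R,6Z)-1-bromo-3,3,7-trimethyl-4-(prop-1-en-2-yl)-8-[(trimethylsilyl)oxy]nona-6,8-dien-2-yl methanesulfonate | C=C(O[Si](C)(C)C)/C(C)=C\C[C@H](C(C)=C)C(C)(C)[C@H](OS(C)(=O)=O)CBr
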